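**Reading the constant.** Thursday's first reading, at 0.833 min with 1.2 M of G charged, shows 23.1% of D turned into J and Q, while hardly any of the G has gone, so we read D as decaying there at the rate k[G][D], with k = 0.263 L mol⁻¹ min⁻¹, a reading that carries the scatter.

all flasks: D 0.20 M
- Sunday's: G 0.33 M; E 0.20 M; run made earlier
- Thursday's: G 1.2 M; E 0.20 M; run made earlier
- alder: G 0.600 M; E 0.200 M; time 15 min
- ash: G 0.800 M; E 0.200 M; time 15 min
- elm: G 0.240 M; E 0.200 M; time 15 min

| run | time / min | J / % | Q / % |
|---|---|---|---|
| Sunday's | 0.667 | 5.9 | 0.1 |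
| Sunday's | 2.00 | 14.3 | 0 |
| Sunday's | 4.00 | 26.0 | 0.8 |
| Sunday's | 6.00 | 32.7 | 0.9 |
| Sunday's | 8.00 | 37.9 | 0.3 |
| Sunday's | 10.0 | 41.6 | 1.6 |
| Thursday's | 0.833 | 22.6 | 0.5 |
| Thursday's | 1.33 | 31.7 | 0.5 |
| Thursday's | 2.50 | 47.6 | 1.5 |
| Thursday's | 4.00 | 57.7 | 2.1 |
| Thursday's | 6.00 | 60.8 | 3.3 |
| Thursday's | 10.0 | 54.5 | 2.3 |

(readings scatter by 0.5 percentage points)

1. which of these holds the largest part of the D at the end of alder (D / Q / J / L)
2. which of these holds the largest part of the D at the end of ash (D / Q / J / L)
3. which of these holds the largest part of the D at the end of elm (D / Q / J / L)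
4. final J in elm, as a percentage of the D charged



**A moving clock.** The reciprocal of k[G] is a time, which for elm at the charged [G] is 15.9 min, and this pseudo-first-order clock would leave 38.9% of D at 15 min. But elm's G stands above its D by a margin Δ = 0.0400 M, less than [D] itself, so holding [G] at its charge is unsafe for elm. If each D takes one G and we neglect the later uptake by J, [G] − [D] stays at Δ, and integrating gives the unspent share of D, f = Δ / ([G]c·exp(kΔt) − [D]c), with c marking charged amounts.

**Our reckoning.** Elm gives f = 49.4%, alder 14.8% and ash 7.22%. At the time of Sunday's last reading the reckoned f is 49.2%, so the J read then is 81.8% of the D reckoned as converted. That share puts J in elm near 41.4%, below D, while we expect J to hold most in alder and ash.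

**The forecast.** It names J for alder, J for ash, D for elm and 36% of J in elm, holding that “G is the budget”. Its holders are ours, but it leaves about 60 percent of D in elm, against our 49.4%.

**The result.** G + Q → L + X (k = 1.48 L mol⁻¹ min⁻¹); G + J → Q + X (k = 0.0588 L mol⁻¹ min⁻¹); J + E → Z (k = 0.114 L mol⁻¹ min⁻¹); D + G → J + X (k = 0.273 L mol⁻¹ min⁻¹)

Elm ends with D at 49.2% beside f = 49.4%, and J at 38.6%. J leads in alder at 53.5% and in ash at 51.5%, so the forecast's holders stand. In a neighbour of elm the holder changes: with 0.41 M of G and the rest as in elm, f is 28.5%, the flask leaves 28.8% of D, and J leads at 50.0%.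

The data are simulated with constants of no real substance, and the scatter is random.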